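**Strategy.** The C12–C13 oxirane of seven-membered ring C (cyathane numbering; C12 carries the methyl, C13 the hydrogen) is read as a masked trisubstituted olefin, so everything rests on the C12–C13 bond. Ring-closing metathesis between the allyl group on quaternary C6 and the 3-methylbut-3-enyl chain on C5 of a trans-fused hydrindanone closes ring C as the C12=C13 cycloheptene in one operation; peracid then attacks anti to the axial C6 methyl. The precursor is assembled on a C3-silyloxy cyclopentene ester by two trans-selective conjugate addition–enolate alkylation events and an intramolecular Horner–Wadsworth–Emmons closure of ring B; the α-methylene hydroxy-lactone is built last from the C3 ketone.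

Key step: step 7

Remark (numbering): ring A = cyclopentane C1–C2–C3–C4–C9 (C2 carries the lactone oxygen, C3 the tertiary OH); ring B = cyclohexane C4–C5–C6–C7–C8–C9; ring C = cycloheptane C5–C10–C11–C12–C13–C14–C6. C15 = methyl on C12, C16 = methyl on C6, C17 = CH2OAc carbon on C9, C18/C19/C20 = lactone α-carbon, exocyclic CH2 and carbonyl. β = face of C17, H5 and the oxirane oxygen; α = face of H4, C16 and the C3 hydroxyl.

Remark (chemistry): compounds 1, 4, 5, 8, 12 and 24 are taken as commercial. In step 1 the ene-ester side of ketone 1 is assumed to act as the large group towards the CBS catalyst.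

## Route

Step 1
Reactants: 1 methyl 3-oxocyclopent-1-ene-1-carboxylate
Product: 2 methyl (R)-3-hydroxycyclopent-1-ene-1-carboxylate
Conditions: (S)-2-methyl-CBS-oxazaborolidine (10 mol %), BH3·SMe2, THF, −20 °C
Reagents that add atoms: none
Why: Corey–Bakshi–Shibata reduction: the (S)-catalyst delivers hydride so that the C3 carbinol is (R) (oxygen α), which is the only external source of absolute configuration in the route, and the electron-poor alkene is not hydroborated at low temperature.

Step 2
Reactants: 2 methyl (R)-3-hydroxycyclopent-1-ene-1-carboxylate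
Product: 3 methyl (R)-3-(tert-butyldimethylsilyloxy)cyclopent-1-ene-1-carboxylate
Conditions: TBSCl, imidazole, DMF, 23 °C
Reagents that add atoms: tert-butyldimethylsilyl chloride, CC(C)(C)[Si](C)(C)Cl
Why: Silyl ether formation on a secondary allylic alcohol; the bulky group shields the α face for step 3 and no stereocentre is touched.

Step 3
Reactants: 3 silyl ether; 4 1,3-dithiane; 5 2-bromo-N-methoxy-N-methylacetamide
Product: 7 ring A Weinreb amide (C4 β-dithianyl, C9 β-CO2Me, C9 α-CH2C(O)N(OMe)Me, C3 α-OTBS), via lithium ketene acetal 6 (not isolated)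
Conditions: 4, n-BuLi, THF, −30 °C; HMPA, then 3, −78 °C; then 5, −78 to −20 °C
Reagents that add atoms: none
Why: Tandem Michael addition–enolate alkylation (dithiane acyl-anion conjugate addition in THF–HMPA): the lithiodithiane adds to C4 anti to the C3 silyloxy group (C5 β, H4 α) and the ester enolate is alkylated at C9 anti to the new C4 substituent, so C9 carries the ester (C17) β and the C8 arm α.

Step 4
Reactants: 7 ring A Weinreb amide; 8 diethyl but-3-en-1-ylphosphonate
Product: 9 β-ketophosphonate (C7 ketone, allyl and phosphonate on C6)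
Conditions: 8, n-BuLi, THF, −78 °C; then 7, −78 to −40 °C; aq. NH4Cl
Reagents that add atoms: none
Why: Acylation of an α-lithiated phosphonate by a Weinreb amide: the chelated tetrahedral adduct stops at the ketone, the neopentyl methyl ester on quaternary C9 is too hindered to compete, and the new phosphonate-bearing carbon is a temporary stereocentre left as a mixture.

Step 5
Reactants: 9 β-ketophosphonate
Product: 11 trans-fused hydrindenone (C7 ketone, C5=C6, allyl on C6, C9 β-CO2Me, H4 α, C3 α-OTBS), via ketophosphonate aldehyde 10 (not isolated)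
Conditions: PhI(O2CCF3)2, NaHCO3, MeCN–H2O (9:1), 0 °C; then LiCl, i-Pr2NEt, MeCN, 23 °C
Reagents that add atoms: water, O
Why: Stork–Zhao oxidative dethioacetalisation followed by intramolecular Horner–Wadsworth–Emmons olefination under Masamune–Roush conditions: the weak amine base olefinates the C5 aldehyde without epimerising C4, so ring B closes trans-fused and no new stereocentre arises.

Step 6
Reactants: 11 hydrindenone; 12 4-bromo-2-methylbut-1-ene
Product: 14 ketone with C5 α-(3-methylbut-3-enyl), C6 α-methyl and C6 β-allyl, via trimethylsilyl enol ether 13 (not isolated)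
Conditions: 12, Mg, THF; CuBr·SMe2 (20 mol %), TMSCl, HMPA, THF, −78 °C, then 11; MeLi, −20 °C; MeI, −20 to 0 °C
Reagents that add atoms: iodomethane, CI
Why: Copper-catalysed conjugate addition with TMSCl acceleration, then regiospecific enolate methylation: the organocopper adds to C5 trans to the C4–C3 bond and anti to the axial C9 ester (chain α, H5 β), and MeI attacks the C6 lithium enolate axially from the α face, which places the methyl α and the allyl β.

Step 7
Reactants: 14 diene ketone
Product: 15 tricyclic ketone with the C12=C13 cycloheptene (ring C closed)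
Conditions: second-generation Hoveyda–Grubbs catalyst (5 mol %), toluene (5 mM), 80 °C
Reagents that add atoms: none
Why: Ring-closing olefin metathesis: the ruthenium alkylidene loads on the monosubstituted allyl terminus, adds to the 1,1-disubstituted C12 alkene to give a ruthenacyclobutane and cycloreverts to the C12=C13 cycloheptene with loss of ethene (Chauvin mechanism). The closest known reaction type is the closure of trisubstituted cycloheptenes by second-generation ruthenium catalysts on cyclohexanes that carry an allyl group on a quaternary carbon and a 3-methylbut-3-enyl chain on the neighbouring carbon. Ring C is closed as a seven-membered ring with both olefin carbons endocyclic, and the ring allows only the Z alkene. No stereocentre is formed; the trans ring fusion is already defined by the C5 and C6 stereocentres of 14 (set in step 6), whose two chains sit trans-diequatorial and gauche and are therefore predisposed to close. The step needs intramolecular closure to win over cross-metathesis dimerisation, which is secured by high dilution, by the absence of any third alkene and by the slow homodimerisation of the 1,1-disubstituted terminus.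

Step 8
Reactants: 15 tricyclic keto ester
Product: 16 diol (C17 primary alcohol, C7 carbinol as either epimer)
Conditions: LiAlH4, THF, 0 to 50 °C
Reagents that add atoms: none
Why: Hydride reduction with LiAlH4 converts the neopentyl ester into the C17 alcohol and the C7 ketone into a carbinol whose configuration is irrelevant because it is removed in step 11.

Step 9
Reactants: 16 diol
Product: 17 C17 acetate with free C7 carbinol
Conditions: Ac2O (1.1 equiv), pyridine, DMAP (cat.), CH2Cl2, 0 °C
Reagents that add atoms: acetic anhydride, CC(=O)OC(C)=O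
Why: Selective acylation: the primary C17 alcohol is acetylated while the C7 carbinol flanked by quaternary C6 stays free; no stereocentre changes.

Step 10
Reactants: 17 hydroxy acetate
Product: 18 C7 O-(imidazol-1-ylthiocarbonyl) derivative
Conditions: 1,1'-thiocarbonyldiimidazole, DMAP, toluene, 90 °C
Reagents that add atoms: 1,1'-thiocarbonyldiimidazole, S=C(n1ccnc1)n1ccnc1
Why: Thioacylation of the hindered secondary alcohol gives the Barton–McCombie substrate under non-basic conditions that leave the acetate intact.

Step 11
Reactants: 18 thiocarbonyl derivative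
Product: 19 C7-deoxy tricycle (C17 acetate, C3 α-OTBS, C12=C13)
Conditions: Bu3SnH, AIBN, toluene, 110 °C
Reagents that add atoms: none
Why: Barton–McCombie deoxygenation: the stannyl radical adds to the thiocarbonyl, the C7 radical is released and is reduced by Bu3SnH faster than it can attack the remote alkene, and the C7 stereocentre disappears.

Step 12
Reactants: 19 cycloheptene
Product: 20 12β,13β-epoxide
Conditions: mCPBA, NaHCO3, CH2Cl2, 0 °C
Reagents that add atoms: 3-chloroperbenzoic acid, OOC(=O)c1cccc(Cl)c1
Why: Prilezhaev epoxidation of the only alkene: in the chair-like ring C the axial C6 methyl screens the α face, so the peracid adds from the β face and sets C12 and C13 together (oxygen β, anti to C16).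

Step 13
Reactants: 20 epoxide silyl ether
Product: 21 C3 α-alcohol
Conditions: TBAF, AcOH, THF, 23 to 40 °C
Reagents that add atoms: none
Why: Fluoride-mediated desilylation buffered with acetic acid frees the C3 alcohol without opening the oxirane or cleaving the acetate.

Step 14
Reactants: 21 alcohol
Product: 22 C3 ketone (trans-fused, H4 α)
Conditions: Dess–Martin periodinane, NaHCO3, CH2Cl2, 0 to 23 °C
Reagents that add atoms: none
Why: Dess–Martin oxidation under bicarbonate buffer is non-enolising, so the trans ring fusion at C4, now α to the ketone, is retained.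

Step 15
Reactants: 22 ketone
Product: 23 C2=C3 enol triflate
Conditions: KHMDS, THF, −78 °C; then PhNTf2, −78 °C
Reagents that add atoms: N-phenylbis(trifluoromethanesulfonimide), O=S(=O)(N(c1ccccc1)S(=O)(=O)C(F)(F)F)C(F)(F)F
Why: Kinetic enolate O-triflation: KHMDS at −78 °C removes a proton from the C2 methylene and not from the ring-fusion methine C4, so the Δ2 enol triflate forms and C4 is not epimerised.

Step 16
Reactants: 24 methyl propiolate
Product: 25 methyl 2-(tributylstannyl)prop-2-enoate
Conditions: Bu3SnH, Pd(PPh3)4 (2 mol %), THF, 0 to 23 °C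
Reagents that add atoms: tributyltin hydride, CCCC[SnH](CCCC)CCCC
Why: Palladium-catalysed syn-hydrostannation of an alkynoate places tin on the α-carbon; no stereocentre is formed.

Step 17
Reactants: 23 enol triflate; 25 stannyl acrylate
Product: 26 diene ester (C2=C3, C3 bearing the C18(=C19H2)CO2Me unit)
Conditions: Pd(PPh3)4 (10 mol %), CuCl, LiCl, DMSO, 50 °C
Reagents that add atoms: none
Why: Stille cross-coupling of an enol triflate with an α-stannyl acrylate, with LiCl and CuCl accelerating transmetalation of the hindered stannane; no stereocentre is formed and oxirane and acetate are inert.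

Step 18
Reactants: 26 diene ester
Product: 27 2α,3α-diol methyl ester
Conditions: OsO4 (5 mol %), NMO, acetone–H2O, 0 to 23 °C
Reagents that add atoms: N-methylmorpholine N-oxide, C[N+]1([O-])CCOCC1; water, O
Why: Upjohn dihydroxylation: OsO4 selects the electron-richer trisubstituted C2=C3 bond over the acrylate alkene and adds from the α face, anti to the axial C17 group, so C3 gets its α-hydroxyl (C18 β) and C2 a temporary α-hydroxyl.

Step 19
Reactants: 27 diol ester
Product: 28 target compound CNP0404717.1
Conditions: Tf2O, pyridine, CH2Cl2, −78 to 0 °C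
Reagents that add atoms: none
Why: Lactonisation with inversion by neighbouring-group participation: the secondary C2 hydroxyl is triflated selectively, the ester carbonyl oxygen on the β-oriented C18 arm displaces the α-triflate from the rear (5-exo-tet) and the methoxy-oxocarbenium ion is demethylated, which gives the cis-fused lactone with the C2 oxygen β.

## Compound list

1 | methyl 3-oxocyclopent-1-ene-1-carboxylate | COC(=O)C1=CC(=O)CC1 | starting material
2 | methyl (R)-3-hydroxycyclopent-1-ene-1-carboxylate | COC(=O)C1=C[C@H](O)CC1 | intermediate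
3 | methyl (R)-3-(tert-butyldimethylsilyloxy)cyclopent-1-ene-1-carboxylate | COC(=O)C1=C[C@H](O[Si](C)(C)C(C)(C)C)CC1 | intermediate
4 | 1,3-dithiane | C1CSCSC1 | starting material
5 | 2-bromo-N-methoxy-N-methylacetamide | BrCC(=O)N(C)OC | starting material
6 | lithium ketene acetal of the C4 dithianyl adduct (C9 enolate; dithianyl trans to OTBS) | C1CC(=C(O[Li])OC)[C@@H](C2SCCCS2)[C@@H]1O[Si](C)(C)C(C)(C)C | intermediate
7 | ring A Weinreb amide: cyclopentane with C3 α-OTBS, C4 β-(1,3-dithian-2-yl), C9 β-CO2Me and C9 α-CH2C(O)N(OMe)Me | C1C[C@](C(=O)OC)(CC(=O)N(C)OC)[C@@H](C2SCCCS2)[C@@H]1O[Si](C)(C)C(C)(C)C | intermediate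
8 | diethyl but-3-en-1-ylphosphonate | C=CCCP(=O)(OCC)OCC | starting material
9 | β-ketophosphonate: as 7 with the C9 α-arm CH2C(O)CH(allyl)P(O)(OEt)2 (phosphonate carbon as a mixture) | C1C[C@](C(=O)OC)(CC(=O)C(CC=C)P(=O)(OCC)OCC)[C@@H](C2SCCCS2)[C@@H]1O[Si](C)(C)C(C)(C)C | intermediate
10 | ketophosphonate aldehyde: as 9 with C4 β-CHO in place of the dithiane | C1C[C@](C(=O)OC)(CC(=O)C(CC=C)P(=O)(OCC)OCC)[C@@H](C=O)[C@@H]1O[Si](C)(C)C(C)(C)C | intermediate
11 | trans-fused hydrindenone: C7 ketone, C5=C6, allyl on C6, C9 β-CO2Me, H4 α, C3 α-OTBS | C1C[C@]2(C(=O)OC)CC(=O)C(CC=C)=C[C@H]2[C@@H]1O[Si](C)(C)C(C)(C)C | intermediate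
12 | 4-bromo-2-methylbut-1-ene | C=C(C)CCBr | starting material
13 | trimethylsilyl enol ether (C6=C7) of the conjugate adduct, C5 α-(3-methylbut-3-enyl), H5 β | C1C[C@]2(C(=O)OC)CC(O[Si](C)(C)C)=C(CC=C)[C@H](CCC(C)=C)[C@H]2[C@@H]1O[Si](C)(C)C(C)(C)C | intermediate
14 | trans-hydrindan-7-one: C5 α-(3-methylbut-3-enyl), C6 α-methyl and β-allyl, C9 β-CO2Me, C3 α-OTBS | C1C[C@]2(C(=O)OC)CC(=O)[C@@](C)(CC=C)[C@H](CCC(C)=C)[C@H]2[C@@H]1O[Si](C)(C)C(C)(C)C | intermediate
15 | tricyclic 5-6-7 ketone: C12=C13 cycloheptene trans-fused at C5/C6, C7 ketone, C9 β-CO2Me, C3 α-OTBS | C1C[C@]2(C(=O)OC)CC(=O)[C@@]3(C)CC=C(C)CC[C@@H]3[C@H]2[C@@H]1O[Si](C)(C)C(C)(C)C | intermediate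
16 | diol: as 15 with C17 CH2OH and C7 CHOH (either epimer) | C1C[C@]2(CO)CC(O)[C@@]3(C)CC=C(C)CC[C@@H]3[C@H]2[C@@H]1O[Si](C)(C)C(C)(C)C | intermediate
17 | C17 acetate with free C7 carbinol | C1C[C@]2(COC(C)=O)CC(O)[C@@]3(C)CC=C(C)CC[C@@H]3[C@H]2[C@@H]1O[Si](C)(C)C(C)(C)C | intermediate
18 | C7 O-(1H-imidazol-1-ylthiocarbonyl) derivative of 17 | C1C[C@]2(COC(C)=O)CC(OC(=S)n4ccnc4)[C@@]3(C)CC=C(C)CC[C@@H]3[C@H]2[C@@H]1O[Si](C)(C)C(C)(C)C | intermediate
19 | C7-deoxy tricycle: C17 acetate, C3 α-OTBS, C12=C13 | C1C[C@]2(COC(C)=O)CC[C@@]3(C)CC=C(C)CC[C@@H]3[C@H]2[C@@H]1O[Si](C)(C)C(C)(C)C | intermediate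
20 | 12β,13β-epoxide of 19 | C1C[C@]2(COC(C)=O)CC[C@@]3(C)C[C@H]4O[C@@]4(C)CC[C@@H]3[C@H]2[C@@H]1O[Si](C)(C)C(C)(C)C | intermediate
21 | epoxy C3 α-alcohol | C1C[C@]2(COC(C)=O)CC[C@@]3(C)C[C@H]4O[C@@]4(C)CC[C@@H]3[C@H]2[C@@H]1O | intermediate
22 | epoxy C3 ketone (H4 α) | C1C[C@]2(COC(C)=O)CC[C@@]3(C)C[C@H]4O[C@@]4(C)CC[C@@H]3[C@H]2C1=O | intermediate
23 | C2=C3 enol triflate | C1[C@]2(COC(C)=O)CC[C@@]3(C)C[C@H]4O[C@@]4(C)CC[C@@H]3[C@H]2C(OS(=O)(=O)C(F)(F)F)=C1 | intermediate
24 | methyl propiolate | C#CC(=O)OC | starting material
25 | methyl 2-(tributylstannyl)prop-2-enoate | C=C(C(=O)OC)[Sn](CCCC)(CCCC)CCCC | intermediate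
26 | diene ester: C2=C3 with methyl 2-propenoate-2-yl on C3 | C1[C@]2(COC(C)=O)CC[C@@]3(C)C[C@H]4O[C@@]4(C)CC[C@@H]3[C@H]2C(C(=C)C(=O)OC)=C1 | intermediate
27 | 2α,3α-diol methyl ester (C18 arm β) | O[C@@H]1C[C@]2(COC(C)=O)CC[C@@]3(C)C[C@H]4O[C@@]4(C)CC[C@@H]3[C@H]2[C@@]1(O)C(=C)C(=O)OC | intermediate
28 | CNP0404717.1 | C=C1C(=O)O[C@H]2C[C@]3(COC(C)=O)CC[C@@]4(C)C[C@H]5O[C@@]5(C)CC[C@@H]4[C@H]3[C@@]12O | target

## Summary and risks

Total step count: 19. Longest linear sequence: 18 steps (steps 1–15 and 17–19; step 16 makes the stannane on a side branch).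

Three steps most likely to fail:

Step 3. The lithiodithiane may add 1,2 to the ester or deprotonate 3 at the γ-position instead of adding 1,4, and the crowded ester enolate may be quenched by proton transfer from 5. The fallback sets out from 3 and replaces the acyl-anion addition by a copper-catalysed conjugate addition of the Tamao reagent (isopropoxydimethylsilyl)methylmagnesium chloride (CuBr·SMe2, TMSCl), then MeLi and 5, to give the silylmethyl Weinreb amide F1. Acylation of lithiated 8 as in step 4 gives the silylmethyl ketophosphonate F2. Tamao–Fleming oxidation (KF, KHCO3, H2O2) gives the primary alcohol F3. Dess–Martin oxidation gives aldehyde 10, and the Masamune–Roush closure of step 5 brings the sequence back to the route at 11.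

Step 6. C-methylation of the hindered tetrasubstituted lithium enolate may be slow, so that O-methylation or proton quench takes over. The fallback sets out from 13, which is isolated after the conjugate addition. Furukawa cyclopropanation (Et2Zn, CH2I2) of the electron-rich silyl enol ether from the α face gives the siloxycyclopropane F4. Ring opening with K2CO3 in MeOH (Conia-type cleavage of the C7–CH2 bond) turns the cyclopropane methylene into the α-methyl group and comes back to the route at 14.

Step 19. A semipinacol-type 1,2-shift or elimination at the C2 triflate may outrun participation of the ester carbonyl. The fallback sets out from 27 and oxidises the secondary C2 alcohol (IBX, DMSO) to the α-hydroxy ketone F5. Reduction with NaBH4/CeCl3 from the open α face gives the 2β-hydroxy ester F6, which lactonises in the flask and comes back to the route at 28.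

## Further compounds

F1 | step 3 | silylmethyl Weinreb amide: as 7 with C4 β-CH2SiMe2(O-i-Pr) in place of the dithiane | C1C[C@](C(=O)OC)(CC(=O)N(C)OC)[C@@H](C[Si](C)(C)OC(C)C)[C@@H]1O[Si](C)(C)C(C)(C)C
F2 | step 3 | silylmethyl ketophosphonate: as 9 with C4 β-CH2SiMe2(O-i-Pr) | C1C[C@](C(=O)OC)(CC(=O)C(CC=C)P(=O)(OCC)OCC)[C@@H](C[Si](C)(C)OC(C)C)[C@@H]1O[Si](C)(C)C(C)(C)C
F3 | step 3 | hydroxymethyl ketophosphonate: as 9 with C4 β-CH2OH | C1C[C@](C(=O)OC)(CC(=O)C(CC=C)P(=O)(OCC)OCC)[C@@H](CO)[C@@H]1O[Si](C)(C)C(C)(C)C
F4 | step 6 | siloxycyclopropane: C6–C7 cyclopropane with the CH2 on the α face, C7 OSiMe3, C6 β-allyl | C1C[C@]2(C(=O)OC)C[C@]4(O[Si](C)(C)C)C[C@]4(CC=C)[C@H](CCC(C)=C)[C@H]2[C@@H]1O[Si](C)(C)C(C)(C)C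
F5 | step 19 | α-hydroxy ketone: C2 ketone, C3 α-OH, methyl ester intact | O=C1C[C@]2(COC(C)=O)CC[C@@]3(C)C[C@H]4O[C@@]4(C)CC[C@@H]3[C@H]2[C@@]1(O)C(=C)C(=O)OC
F6 | step 19 | 2β,3α-diol methyl ester | O[C@H]1C[C@]2(COC(C)=O)CC[C@@]3(C)C[C@H]4O[C@@]4(C)CC[C@@H]3[C@H]2[C@@]1(O)C(=C)C(=O)OC
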